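**Retrosynthetic overview**

1. Ring A is made last, from a four-carbon unit (angular-methyl carbon, the later CHBr carbon as a ketone, and a vinyl group) and a two-carbon unit (the ring-fusion CH and the later carbinol carbon, as an (E)-vinyl sulfone). Both bonds that join them form in one anionic double Michael cascade, which also closes ring B.
2. Enabling feature: in ring A the quaternary angular-methyl carbon sits next to the ring-fusion CH, CHBr is flanked by that quaternary carbon and a CH2 (the α′/C=O/vinyl pattern of a vinyl ketone), and the carbinol carbon sits next to the ring-fusion CH (the pattern of an acceptor). The quaternary bridgehead carbon of the bicyclo[2.2.1]heptane and its exo-substituted neighbour hold the two tether ends gauche (about 45°), so ring B can close through one chair only.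
3. The bicyclo[2.2.1]heptane comes from a catalytic asymmetric Diels–Alder reaction of a 1-alkyl-2-silyloxycyclopentadiene with (E)-4,4-dimethoxybut-2-enal; the formyl group steers regio- and endo-selectivity and is then removed. The exo carbinol with endo isopropyl follows by enol triflate, Negishi coupling and Mukaiyama hydration.
4. End game: ring-A enol triflate to alkenyl bromide, HAT hydrogenation to the equatorial bromide, sulfone to ketone, and methyl addition on the equatorial side to give the axial hydroxyl.
5. Ring order: cyclopentene (purchased), then the bicyclo[2.2.1]heptane (step 4), then rings B and A together (step 14).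

Key step: step 14

Remark (assumption on the chemistry): the methyl-bearing CH of the side chain (compounds 4, 7–18) is carried as an epimeric mixture, because it becomes a planar enolate carbon in step 14. The allylic carbinol of 15–17 and the sulfone-bearing carbon of 21–24 are also uncontrolled; they are removed in steps 13 and 17. These centres are written without configuration. Compounds 1, 3 and 6 are taken as commercial. Locants in the names of 7–18 refer to the bicyclo[2.2.1]heptane (C1 = substituted bridgehead, C2 = ketone/carbinol carbon, C6 = carbon with the exo one-carbon substituent); absolute configuration is as in the SMILES. The catalyst enantiomer in step 4 is assigned from the usual binding model and is the least secure assignment in the route.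

Step 1
Reactants: 1 ethyl 4-bromo-2-methylbutanoate (racemic)
Product: 2 ethyl 4-iodo-2-methylbutanoate (racemic)
Conditions: NaI, acetone, reflux
Reagents that add atoms: sodium iodide, [Na+].[I-]
Why: Finkelstein halide exchange (SN2), driven by precipitation of NaBr, gives the more reactive primary iodide; no stereocentre is touched.

Step 2
Reactants: 3 cyclopent-2-en-1-one; 2 ethyl 4-iodo-2-methylbutanoate
Product: 4 ethyl 2-methyl-4-(2-oxocyclopent-3-en-1-yl)butanoate (diastereomer mixture)
Conditions: LDA, THF, −78 °C; then 2, DMPU, −78 → −20 °C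
Reagents that add atoms: none
Why: Kinetic deprotonation of the enone at the α′-carbon gives the cross-conjugated lithium dienolate, whose C-alkylation by the primary iodide (enolate alkylation) installs the whole side chain; the two stereocentres of 4 are not controlled because both become planar later (steps 3 and 14).

Step 3
Reactants: 4 ethyl 2-methyl-4-(2-oxocyclopent-3-en-1-yl)butanoate
Product: 5 ethyl 2-methyl-4-[2-(triisopropylsilyloxy)cyclopenta-1,3-dien-1-yl]butanoate
Conditions: TIPSOTf, Et3N, CH2Cl2, 0 °C
Reagents that add atoms: triisopropylsilyl trifluoromethanesulfonate, CC(C)[Si](C(C)C)(C(C)C)OS(=O)(=O)C(F)(F)F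
Why: Soft enolization (O-silylation, then loss of the α′-proton to the amine) gives the cross-conjugated 2-silyloxy diene with the alkyl group on a diene terminus; it is used at once to avoid 1,5-hydrogen shifts.

Step 4
Reactants: 5 ethyl 2-methyl-4-[2-(triisopropylsilyloxy)cyclopenta-1,3-dien-1-yl]butanoate; 6 (E)-4,4-dimethoxybut-2-enal
Product: 8 ethyl 4-[6-exo-(dimethoxymethyl)-5-endo-formyl-2-oxobicyclo[2.2.1]hept-1-yl]-2-methylbutanoate, via cycloadduct silyl enol ether 7 (not isolated)
Conditions: (R)-3,3-diphenyl-1-(2-methylphenyl)tetrahydro-1H,3H-pyrrolo[1,2-c][1,3,2]oxazaborole·HNTf2 (20 mol%), CH2Cl2, −78 → −40 °C; then Bu4NF, AcOH, THF, 0 °C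
Reagents that add atoms: none
Why: Asymmetric Diels–Alder reaction under a chiral oxazaborolidinium Lewis acid: the silyloxy group makes the alkyl-bearing diene terminus the nucleophilic one, so it bonds to the β-carbon of the formyl-activated enal and creates the quaternary bridgehead; the formyl group goes endo so that the trans acetal is exo; attack on the 2Si,3Si face of the bound s-trans enal (the face expected to be left open by the (R)-catalyst) fixes the absolute configuration of all four stereocentres; buffered fluoride then unmasks the C2 ketone.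

Step 5
Reactants: 8 ethyl 4-[6-exo-(dimethoxymethyl)-5-endo-formyl-2-oxobicyclo[2.2.1]hept-1-yl]-2-methylbutanoate
Product: 9 ethyl 4-[6-exo-(dimethoxymethyl)-2-oxobicyclo[2.2.1]hept-1-yl]-2-methylbutanoate
Conditions: [Rh(cod)Cl]2 (5 mol%), dppp (10 mol%), diglyme, 160 °C
Reagents that add atoms: none
Why: Rhodium-catalysed decarbonylation (Tsuji–Wilkinson type: formyl C–H oxidative addition, CO extrusion, C–H reductive elimination) replaces the formyl group, which has done its work as regio- and endo-controller, by hydrogen; C6 should not be touched.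

Step 6
Reactants: 9 ethyl 4-[6-exo-(dimethoxymethyl)-2-oxobicyclo[2.2.1]hept-1-yl]-2-methylbutanoate
Product: 10 ethyl 4-[6-exo-(dimethoxymethyl)-2-(trifluoromethylsulfonyloxy)bicyclo[2.2.1]hept-2-en-1-yl]-2-methylbutanoate
Conditions: KHMDS, THF, −78 °C; then PhNTf2, −78 → 0 °C
Reagents that add atoms: N-phenylbis(trifluoromethanesulfonimide), O=S(=O)(N(c1ccccc1)S(=O)(=O)C(F)(F)F)C(F)(F)F
Why: The ketone can enolize only towards C3 (C1 is a quaternary bridgehead), so enolate formation and O-triflation (enol triflate synthesis) are regiospecific; the ester α-proton is much less acidic.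

Step 7
Reactants: 10 ethyl 4-[6-exo-(dimethoxymethyl)-2-(trifluoromethylsulfonyloxy)bicyclo[2.2.1]hept-2-en-1-yl]-2-methylbutanoate
Product: 11 ethyl 4-[6-exo-(dimethoxymethyl)-2-isopropylbicyclo[2.2.1]hept-2-en-1-yl]-2-methylbutanoate
Conditions: iPrZnBr, Pd(dppf)Cl2 (5 mol%), THF, 50 °C
Reagents that add atoms: isopropylzinc bromide, CC(C)[Zn]Br
Why: Negishi cross-coupling of the alkenyl triflate with a secondary alkylzinc; the wide-bite-angle dppf ligand favours reductive elimination over β-hydride isomerization to n-propyl, and ester and acetal are inert.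

Step 8
Reactants: 11 ethyl 4-[6-exo-(dimethoxymethyl)-2-isopropylbicyclo[2.2.1]hept-2-en-1-yl]-2-methylbutanoate
Product: 13 ethyl 4-[6-exo-(dimethoxymethyl)-2-exo-hydroxy-2-endo-isopropylbicyclo[2.2.1]hept-1-yl]-2-methylbutanoate, via tertiary hydroperoxide 12 (not isolated)
Conditions: Co(acac)2 (20 mol%), PhSiH3, O2 (1 atm), iPrOH, rt
Reagents that add atoms: dioxygen, O=O
Why: Mukaiyama hydration: cobalt-hydride hydrogen atom transfer to C3 gives the tertiary 2-norbornyl radical, which O2 traps on the exo face (the endo face is screened by the C5–C6 bridge), and the hydroperoxide is reduced by the silane, so the hydroxyl is exo and the isopropyl group endo as in the target.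

Step 9
Reactants: 13 ethyl 4-[6-exo-(dimethoxymethyl)-2-exo-hydroxy-2-endo-isopropylbicyclo[2.2.1]hept-1-yl]-2-methylbutanoate
Product: 14 4-[6-exo-(dimethoxymethyl)-2-exo-hydroxy-2-endo-isopropylbicyclo[2.2.1]hept-1-yl]-2-methylbutanal
Conditions: DIBAL-H (2.2 equiv), CH2Cl2, −78 °C; aq. Rochelle salt
Reagents that add atoms: none
Why: DIBAL-H partial reduction of the ester stops at the aldehyde because the aluminium hemiacetal is stable at −78 °C; one equivalent is consumed by the tertiary hydroxyl and the acetal is untouched.

Step 10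
Reactants: 14 4-[6-exo-(dimethoxymethyl)-2-exo-hydroxy-2-endo-isopropylbicyclo[2.2.1]hept-1-yl]-2-methylbutanal
Product: 15 6-[6-exo-(dimethoxymethyl)-2-exo-hydroxy-2-endo-isopropylbicyclo[2.2.1]hept-1-yl]-4-methylhex-1-en-3-ol
Conditions: CH2=CHMgBr (2.5 equiv), THF, −78 → 0 °C
Reagents that add atoms: vinylmagnesium bromide, C=C[Mg]Br
Why: Grignard 1,2-addition to the aldehyde; the new carbinol centre is uncontrolled and is removed by oxidation in step 13.

Step 11
Reactants: 15 6-[6-exo-(dimethoxymethyl)-2-exo-hydroxy-2-endo-isopropylbicyclo[2.2.1]hept-1-yl]-4-methylhex-1-en-3-ol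
Product: 16 2-exo-hydroxy-1-(4-hydroxy-3-methylhex-5-en-1-yl)-2-endo-isopropylbicyclo[2.2.1]heptane-6-exo-carbaldehyde
Conditions: PPTS (cat.), acetone/H2O, 40 °C
Reagents that add atoms: water, O
Why: Mild acid-catalysed acetal hydrolysis frees the C6 aldehyde under conditions that should spare the tertiary 2-norbornanol and the allylic alcohol; the exo aldehyde should not lactolize with the exo hydroxyl at C2 because the two exo bonds diverge.

Step 12
Reactants: 16 2-exo-hydroxy-1-(4-hydroxy-3-methylhex-5-en-1-yl)-2-endo-isopropylbicyclo[2.2.1]heptane-6-exo-carbaldehyde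
Product: 17 6-[2-exo-hydroxy-2-endo-isopropyl-6-exo-[(E)-2-(phenylsulfonyl)ethenyl]bicyclo[2.2.1]hept-1-yl]-4-methylhex-1-en-3-ol
Conditions: (EtO)2P(O)CH2SO2Ph, NaH, THF, 0 °C → rt
Reagents that add atoms: diethyl [(phenylsulfonyl)methyl]phosphonate, CCOP(=O)(CS(=O)(=O)c1ccccc1)OCC
Why: Horner–Wadsworth–Emmons olefination with the sulfonyl-stabilised phosphonate anion gives the (E)-vinyl sulfone; the anion is too weakly basic to deprotonate the hydroxyls.

Step 13
Reactants: 17 6-[2-exo-hydroxy-2-endo-isopropyl-6-exo-[(E)-2-(phenylsulfonyl)ethenyl]bicyclo[2.2.1]hept-1-yl]-4-methylhex-1-en-3-ol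
Product: 18 6-[2-exo-hydroxy-2-endo-isopropyl-6-exo-[(E)-2-(phenylsulfonyl)ethenyl]bicyclo[2.2.1]hept-1-yl]-4-methylhex-1-en-3-one
Conditions: Dess–Martin periodinane, NaHCO3, CH2Cl2, 0 °C
Reagents that add atoms: none
Why: Dess–Martin oxidation of the secondary allylic alcohol gives the vinyl ketone under buffered, non-nucleophilic conditions; the tertiary alcohol cannot be oxidised, and 18 is used at once.

Step 14
Reactants: 18 6-[2-exo-hydroxy-2-endo-isopropyl-6-exo-[(E)-2-(phenylsulfonyl)ethenyl]bicyclo[2.2.1]hept-1-yl]-4-methylhex-1-en-3-one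
Product: 21 tetracyclic ring-A enol triflate (OTf on the later C–Br carbon; C=C towards the adjacent CH; PhSO2 on the later carbinol carbon; trans ring fusion), via ring-B carbanion 19 (not isolated), via tetracyclic lithium enolate 20 (not isolated)
Conditions: LiHMDS (2.3 equiv), THF (0.01 M), −78 → −20 °C; then PhNTf2, −78 → 0 °C
Reagents that add atoms: N-phenylbis(trifluoromethanesulfonimide), O=S(=O)(N(c1ccccc1)S(=O)(=O)C(F)(F)F)C(F)(F)F
Why: LiHMDS deprotonates the hydroxyl and then the tertiary α′-C–H of the vinyl ketone; the cross-conjugated lithium dienolate adds through its substituted α-carbon to the β-carbon of the vinyl sulfone (first new bond, 6-exo-trig, closes ring B), the α-sulfonyl carbanion 19 adds to the terminal carbon of the regenerated vinyl ketone (second new bond, 6-endo-trig, closes ring A), and the regiodefined enolate 20 is trapped on oxygen by PhNTf2. The closest known reaction type is the intramolecular double Michael reaction of α′-enolizable enones carrying a tethered acceptor (an anionic formal [4+2] cycloaddition), combined with enolate O-triflation. The new ring-fusion CH and the quaternary angular-methyl carbon are controlled by the bicyclo[2.2.1]heptane: its bridgehead carbon and exo C6 substituent are held gauche, so ring B can close through one chair only, in which the one-carbon bridge is axial; an axial sulfonylvinyl group would clash with this bridge and the oxy-dienyl group is larger than methyl, so both π-systems sit equatorial and the ring-fusion hydrogen and the angular methyl end trans-diaxial, which is the trans-decalin of the target. The configuration of the enolate carbon is erased on deprotonation, so both side-chain epimers of 18 converge, and the sulfone-bearing carbon need not be controlled because it becomes a ketone in step 17. The step needs α′-deprotonation to outrun γ-deprotonation of the vinyl sulfone and intermolecular Michael addition; the γ-hydrogen is a shielded endo C–H on the bicycle, the vinyl ketone is masked as the dienolate until ring B has formed, and high dilution is used.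

Step 15
Reactants: 21 tetracyclic ring-A enol triflate
Product: 22 tetracyclic ring-A alkenyl bromide (Br in place of OTf; PhSO2 on the later carbinol carbon)
Conditions: Ni(cod)2 (10 mol%), LiBr, DMA/THF, rt
Reagents that add atoms: lithium bromide, [Li+].[Br-]
Why: Nickel-catalysed halide exchange of an alkenyl triflate (oxidative addition of zerovalent nickel to the C–OTf bond, triflate–bromide exchange at nickel, C–Br reductive elimination) gives the alkenyl bromide with the double bond in place; sulfone and hydroxyl are inert.

Step 16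
Reactants: 22 tetracyclic ring-A alkenyl bromide
Product: 23 tetracyclic equatorial bromide (target skeleton with PhSO2 and H on the later carbinol carbon)
Conditions: Mn(dpm)3 (10 mol%), PhSiH3, t-BuOOH, iPrOH, rt
Reagents that add atoms: none
Why: Metal-hydride hydrogen atom transfer hydrogenation, a method that reduces haloalkenes without hydrodehalogenation: the manganese hydride delivers a hydrogen atom to the CH terminus, and the α-bromo radical should accept the second hydrogen on the axial side (anti to the angular methyl, away from the flanking quaternary carbon), so that bromine ends equatorial, the more stable epimer, as in the target.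

Step 17
Reactants: 23 tetracyclic equatorial bromide
Product: 25 tetracyclic bromo ketone (C=O at the later carbinol carbon), via α-silyloxy sulfone 24 (not isolated)
Conditions: LDA (2.2 equiv), THF, −78 °C; then Me3SiOOSiMe3, −78 → 0 °C; pH 7 buffer
Reagents that add atoms: bis(trimethylsilyl) peroxide, C[Si](C)(C)OO[Si](C)(C)C
Why: Oxidative desulfonylation: the α-sulfonyl carbanion is oxygenated at carbon by the silyl peroxide and the α-silyloxy sulfone collapses to the ketone with loss of benzenesulfinate; the equatorial bromide has no anti-periplanar hydrogen for E2, and a neutral work-up avoids base-induced 1,3-elimination of the γ-bromo ketone.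

Step 18
Reactants: 25 tetracyclic bromo ketone
Product: 26 CNP0362628.1 (target)
Conditions: MeMgBr, CeCl3, THF, −78 °C
Reagents that add atoms: methylmagnesium bromide, C[Mg]Br
Why: Organocerium (Grignard-type) 1,2-addition: the weakly basic reagent adds faster than it enolizes, and it approaches on the equatorial side because the axial side is blocked by the 1,3-diaxial angular methyl group, which should give the axial hydroxyl and equatorial methyl of the target.

**Compound list**

1 | ethyl 4-bromo-2-methylbutanoate (racemic) | CCOC(=O)C(C)CCBr | starting material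
2 | ethyl 4-iodo-2-methylbutanoate (racemic) | CCOC(=O)C(C)CCI | intermediate
3 | cyclopent-2-en-1-one | O=C1C=CCC1 | starting material
4 | ethyl 2-methyl-4-(2-oxocyclopent-3-en-1-yl)butanoate (diastereomer mixture) | CCOC(=O)C(C)CCC1CC=CC1=O | intermediate
5 | ethyl 2-methyl-4-[2-(triisopropylsilyloxy)cyclopenta-1,3-dien-1-yl]butanoate | CCOC(=O)C(C)CCC1=C(O[Si](C(C)C)(C(C)C)C(C)C)C=CC1 | intermediate
6 | (E)-4,4-dimethoxybut-2-enal | COC(OC)/C=C/C=O | starting material
7 | ethyl 4-[6-exo-(dimethoxymethyl)-5-endo-formyl-2-(triisopropylsilyloxy)bicyclo[2.2.1]hept-2-en-1-yl]-2-methylbutanoate | CC(C)[Si](C(C)C)(C(C)C)OC1=C[C@@H]2[C@H](C=O)[C@@H](C(OC)OC)[C@@]1(CCC(C)C(=O)OCC)C2 | intermediate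
8 | ethyl 4-[6-exo-(dimethoxymethyl)-5-endo-formyl-2-oxobicyclo[2.2.1]hept-1-yl]-2-methylbutanoate | O=C1C[C@@H]2[C@H](C=O)[C@@H](C(OC)OC)[C@@]1(CCC(C)C(=O)OCC)C2 | intermediate
9 | ethyl 4-[6-exo-(dimethoxymethyl)-2-oxobicyclo[2.2.1]hept-1-yl]-2-methylbutanoate | O=C1C[C@@H]2C[C@@H](C(OC)OC)[C@@]1(CCC(C)C(=O)OCC)C2 | intermediate
10 | ethyl 4-[6-exo-(dimethoxymethyl)-2-(trifluoromethylsulfonyloxy)bicyclo[2.2.1]hept-2-en-1-yl]-2-methylbutanoate | O=S(=O)(OC1=C[C@@H]2C[C@@H](C(OC)OC)[C@@]1(CCC(C)C(=O)OCC)C2)C(F)(F)F | intermediate
11 | ethyl 4-[6-exo-(dimethoxymethyl)-2-isopropylbicyclo[2.2.1]hept-2-en-1-yl]-2-methylbutanoate | CC(C)C1=C[C@@H]2C[C@@H](C(OC)OC)[C@@]1(CCC(C)C(=O)OCC)C2 | intermediate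
12 | ethyl 4-[6-exo-(dimethoxymethyl)-2-exo-hydroperoxy-2-endo-isopropylbicyclo[2.2.1]hept-1-yl]-2-methylbutanoate | CC(C)[C@]1(OO)C[C@@H]2C[C@@H](C(OC)OC)[C@@]1(CCC(C)C(=O)OCC)C2 | intermediate
13 | ethyl 4-[6-exo-(dimethoxymethyl)-2-exo-hydroxy-2-endo-isopropylbicyclo[2.2.1]hept-1-yl]-2-methylbutanoate | CC(C)[C@]1(O)C[C@@H]2C[C@@H](C(OC)OC)[C@@]1(CCC(C)C(=O)OCC)C2 | intermediate
14 | 4-[6-exo-(dimethoxymethyl)-2-exo-hydroxy-2-endo-isopropylbicyclo[2.2.1]hept-1-yl]-2-methylbutanal | CC(C)[C@]1(O)C[C@@H]2C[C@@H](C(OC)OC)[C@@]1(CCC(C)C=O)C2 | intermediate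
15 | 6-[6-exo-(dimethoxymethyl)-2-exo-hydroxy-2-endo-isopropylbicyclo[2.2.1]hept-1-yl]-4-methylhex-1-en-3-ol | CC(C)[C@]1(O)C[C@@H]2C[C@@H](C(OC)OC)[C@@]1(CCC(C)C(O)C=C)C2 | intermediate
16 | 2-exo-hydroxy-1-(4-hydroxy-3-methylhex-5-en-1-yl)-2-endo-isopropylbicyclo[2.2.1]heptane-6-exo-carbaldehyde | CC(C)[C@]1(O)C[C@@H]2C[C@@H](C=O)[C@@]1(CCC(C)C(O)C=C)C2 | intermediate
17 | 6-[2-exo-hydroxy-2-endo-isopropyl-6-exo-[(E)-2-(phenylsulfonyl)ethenyl]bicyclo[2.2.1]hept-1-yl]-4-methylhex-1-en-3-ol | CC(C)[C@]1(O)C[C@@H]2C[C@@H](/C=C/S(=O)(=O)c3ccccc3)[C@@]1(CCC(C)C(O)C=C)C2 | intermediate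
18 | 6-[2-exo-hydroxy-2-endo-isopropyl-6-exo-[(E)-2-(phenylsulfonyl)ethenyl]bicyclo[2.2.1]hept-1-yl]-4-methylhex-1-en-3-one | CC(C)[C@]1(O)C[C@@H]2C[C@@H](/C=C/S(=O)(=O)c3ccccc3)[C@@]1(CCC(C)C(=O)C=C)C2 | intermediate
19 | dilithium alkoxide/α-sulfonyl carbanion after closure of ring B (vinyl ketone still open) | [Li+].[Li+].CC(C)[C@]1([O-])C[C@@H]2C[C@H]3[C@H]([CH-]S(=O)(=O)c4ccccc4)[C@](C)(CC[C@@]31C2)C(=O)C=C | intermediate
20 | dilithium alkoxide/ring-A enolate of the tetracyclic keto sulfone | [Li+].[Li+].CC(C)[C@]1([O-])C[C@@H]2C[C@H]3[C@H]4[C@](C)(CC[C@@]31C2)C([O-])=CCC4S(=O)(=O)c1ccccc1 | intermediate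
21 | tetracyclic ring-A enol triflate with PhSO2 on the later carbinol carbon | CC(C)[C@]1(O)C[C@@H]2C[C@H]3[C@H]4[C@](C)(CC[C@@]31C2)C(OS(=O)(=O)C(F)(F)F)=CCC4S(=O)(=O)c1ccccc1 | intermediate
22 | tetracyclic ring-A alkenyl bromide with PhSO2 on the later carbinol carbon | CC(C)[C@]1(O)C[C@@H]2C[C@H]3[C@H]4[C@](C)(CC[C@@]31C2)C(Br)=CCC4S(=O)(=O)c1ccccc1 | intermediate
23 | tetracyclic equatorial bromide with PhSO2 on the later carbinol carbon | CC(C)[C@]1(O)C[C@@H]2C[C@H]3[C@H]4[C@](C)(CC[C@@]31C2)[C@@H](Br)CCC4S(=O)(=O)c1ccccc1 | intermediate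
24 | lithium alkoxide of the α-(trimethylsilyloxy) sulfone | [Li+].CC(C)[C@]1([O-])C[C@@H]2C[C@H]3[C@H]4[C@](C)(CC[C@@]31C2)[C@@H](Br)CCC4(O[Si](C)(C)C)S(=O)(=O)c1ccccc1 | intermediate
25 | tetracyclic bromo ketone (C=O at the later carbinol carbon) | CC(C)[C@]1(O)C[C@@H]2C[C@H]3[C@H]4[C@](C)(CC[C@@]31C2)[C@@H](Br)CCC4=O | intermediate
26 | CNP0362628.1 | CC(C)[C@]1(O)C[C@@H]2C[C@H]3[C@H]4[C@](C)(CC[C@@]31C2)[C@@H](Br)CC[C@@]4(C)O | target

**Step count and risks**

Total step count: 18. Longest linear sequence: 18 steps (1 → 26; 3 enters in step 2, 6 in step 4).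

Steps most likely to fail:

1. Step 14. γ-Deprotonation of the vinyl sulfone or anionic oligomerisation of the vinyl ketone may compete with α′-deprotonation, or the first Michael addition may close ring B with poor preference for the diequatorial arrangement. The fallback is a neutral, silyl-mediated cyclization that needs no strong base. It sets out from 18: Me3SiOTf and Et3N (CH2Cl2, 0 °C) give the O-silylated 2-silyloxy diene F1 (tertiary OSiMe3; dienol ether as a geometric mixture). Heating F1 in toluene at 140 °C with ZnCl2 (10 mol%) effects the intramolecular [4+2] cycloaddition, stepwise (Mukaiyama–Michael, then Michael) under the Lewis acid so that both enol ether geometries are used, to the ring-A trimethylsilyl enol ether F2. CsF and PhNTf2 in DME convert the silyl enol ether into the enol triflate and free the tertiary hydroxyl, which comes back to the route at 21.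

2. Step 4. The hindered, fully substituted diene terminus may react sluggishly with the catalyst-bound enal, 1,2-addition to the formyl group may compete, or facial discrimination may be poor. The fallback gives up catalyst control and resolves. It sets out from 5: an uncatalysed thermal Diels–Alder reaction with 6 (toluene, 80 °C, sealed tube) gives the racemic cycloadduct silyl enol ether F3, Bu4NF/AcOH gives the racemic keto aldehyde F4, and preparative chromatography on a chiral stationary phase separates the enantiomers, which comes back to the route at 8.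

3. Step 16. Reductive loss of bromine, or hydrogen delivery to the wrong face (axial bromide), may occur. The fallback installs bromine by substitution with inversion. It sets out from enolate 20: the cascade of step 14 is quenched with aqueous NH4Cl instead of PhNTf2 to give the keto sulfone F5. L-Selectride (THF, −78 °C) attacks the ring-A ketone on the equatorial side and gives the axial alcohol F6. PPh3 and CBr4 (Appel reaction, CH2Cl2, 0 °C → rt) convert the secondary alcohol with inversion into the equatorial bromide, which comes back to the route at 23; the tertiary alcohol is too hindered to react.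

Further compounds
F1 | step 14 | trimethylsilyl ether of 18 at the tertiary hydroxyl with the ketone as its trimethylsilyl dienol ether (geometric mixture) | CC(C)[C@]1(O[Si](C)(C)C)C[C@@H]2C[C@@H](/C=C/S(=O)(=O)c3ccccc3)[C@@]1(CCC(C)=C(O[Si](C)(C)C)C=C)C2
F2 | step 14 | tetracyclic ring-A trimethylsilyl enol ether with tertiary OSiMe3 and PhSO2 on the later carbinol carbon | CC(C)[C@]1(O[Si](C)(C)C)C[C@@H]2C[C@H]3[C@H]4[C@](C)(CC[C@@]31C2)C(O[Si](C)(C)C)=CCC4S(=O)(=O)c1ccccc1
F3 | step 4 | racemic cycloadduct silyl enol ether (racemate of 7; one enantiomer drawn) | CC(C)[Si](C(C)C)(C(C)C)OC1=C[C@@H]2[C@H](C=O)[C@@H](C(OC)OC)[C@@]1(CCC(C)C(=O)OCC)C2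
F4 | step 4 | racemic keto aldehyde (racemate of 8; one enantiomer drawn) | O=C1C[C@@H]2[C@H](C=O)[C@@H](C(OC)OC)[C@@]1(CCC(C)C(=O)OCC)C2
F5 | step 16 | tetracyclic keto sulfone (C=O at the later C–Br carbon; PhSO2 on the later carbinol carbon) | CC(C)[C@]1(O)C[C@@H]2C[C@H]3[C@H]4[C@](C)(CC[C@@]31C2)C(=O)CCC4S(=O)(=O)c1ccccc1
F6 | step 16 | tetracyclic axial secondary alcohol (OH on the later C–Br carbon, opposite face to Br of the target) | CC(C)[C@]1(O)C[C@@H]2C[C@H]3[C@H]4[C@](C)(CC[C@@]31C2)[C@H](O)CCC4S(=O)(=O)c1ccccc1
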